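**Retrosynthetic overview**
- Target 20 comes from hydroxyquinone 19 by O-methylation, and 19 from 14 by a Hooker oxidation that opens ring A, expels C3 as CO2 and re-closes the ring with the former C2-methyl carbon as the new C3–H.
- The feature that dictates this: in ring A the methoxy group sits on C2, beside the C1 carbonyl that is peri to C8 and its trimethoxyphenyl ring C, whereas a polar aryne annulation places the oxygenated carbon on C3, so C2 and C3 must exchange roles.
- 14 comes from keto ester 12 by Claisen ring closure and autoxidation (first closure of ring A); 12 comes from aryne 10 and methyl 3-oxopentanoate 9 (new C–C bonds at C4a and C8a).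
- Aryne precursor 8 comes from 3,4-dimethylphenol 1 (ring B) by bromination, iodination, Suzuki coupling with 4 (ring C attached) and a one-flask silylation, retro-Brook shift and triflation.
- Ring order: ring B is bought, ring C is joined in step 3, ring A is closed in step 6, then contracted and re-closed in step 7.

Key step: step 7

Remark: the naphthoquinone numbering of 20 is used throughout (C1 is the carbonyl beside C2 and peri to C8; C4a and C8a are the fusion carbons). The target has no stereocentre and its C8–aryl axis is unspecified, so all compounds are taken as racemic about that axis.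

**Step 1**
Reactants: 1 3,4-dimethylphenol
Product: 2 2-bromo-4,5-dimethylphenol
Conditions: NBS, i-Pr2NH (cat.), CH2Cl2, 0 °C
Reagents that add atoms: N-bromosuccinimide, O=C1CCC(=O)N1Br
Why: Electrophilic aromatic bromination of a para-blocked phenol goes ortho to the hydroxyl, and the ortho site that is not flanked by a methyl group (and is para to the C3 methyl) should react first, with one equivalent of reagent limiting dibromination.

**Step 2**
Reactants: 2 2-bromo-4,5-dimethylphenol
Product: 3 6-bromo-2-iodo-3,4-dimethylphenol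
Conditions: NIS, TsOH·H2O (cat.), MeCN, rt
Reagents that add atoms: N-iodosuccinimide, O=C1CCC(=O)N1I
Why: Electrophilic aromatic iodination should take the only remaining position ortho to the hydroxyl, the other ring C–H being meta to it and unactivated.

**Step 3**
Reactants: 3 6-bromo-2-iodo-3,4-dimethylphenol; 4 2,4,5-trimethoxyphenylboronic acid
Product: 5 6-bromo-3,4-dimethyl-2-(2,4,5-trimethoxyphenyl)phenol
Conditions: Pd(PPh3)4 (cat.), Na2CO3, DME/H2O, 85 °C
Reagents that add atoms: none
Why: Suzuki–Miyaura coupling in which zerovalent palladium inserts into the C–I bond far faster than into the C–Br bond, so that with about one equivalent of 4 and this moderately active catalyst the bromide needed in step 4 should be kept.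

**Step 4**
Reactants: 5 6-bromo-3,4-dimethyl-2-(2,4,5-trimethoxyphenyl)phenol
Product: 8 3,4-dimethyl-2-(2,4,5-trimethoxyphenyl)-6-(trimethylsilyl)phenyl trifluoromethanesulfonate, via trimethylsilyl ether 6 (not isolated), via lithium phenoxide 7 (not isolated)
Conditions: HMDS, THF, 70 °C, then evaporation; n-BuLi, THF, −78 °C; Tf2O, −78 °C to rt
Reagents that add atoms: hexamethyldisilazane, C[Si](C)(C)N[Si](C)(C)C; trifluoromethanesulfonic anhydride, O=S(=O)(OS(=O)(=O)C(F)(F)F)C(F)(F)F
Why: O-Silylation, bromine–lithium exchange and the 1,3 oxygen-to-carbon silyl shift (retro-Brook rearrangement) deliver the ortho-silyl phenoxide, which is O-triflated in the same flask, the standard way from an ortho-bromophenol to a silylaryl triflate.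

**Step 5**
Reactants: 8 3,4-dimethyl-2-(2,4,5-trimethoxyphenyl)-6-(trimethylsilyl)phenyl trifluoromethanesulfonate; 9 methyl 3-oxopentanoate (in excess)
Product: 12 methyl 2-[4,5-dimethyl-2-propanoyl-3-(2,4,5-trimethoxyphenyl)phenyl]acetate, via aryne 10 (not isolated), via benzocyclobutene alkoxide 11 (not isolated)
Conditions: CsF, MeCN, 80 °C
Reagents that add atoms: none
Why: Fluoride-induced 1,2-elimination (Kobayashi method) gives aryne 10, and its acyl-alkylation by the β-keto ester should proceed by enolate C-attack at the aryne carbon remote from ring C (C4a), since the twisted C8 aryl group shields C8a and stabilises the aryl anion developing there, followed by closure of that anion onto the ketone to alkoxide 11 and retro-aldol fragmentation, which leaves the propanoyl group on C8a and the acetate arm on C4a.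

**Step 6**
Reactants: 12 methyl 2-[4,5-dimethyl-2-propanoyl-3-(2,4,5-trimethoxyphenyl)phenyl]acetate
Product: 14 3-hydroxy-2,6,7-trimethyl-8-(2,4,5-trimethoxyphenyl)naphthalene-1,4-dione, via naphthalene-1,3-diol 13 (not isolated)
Conditions: NaOMe, MeOH, 65 °C; then air, rt; aq. HCl work-up
Reagents that add atoms: dioxygen, O=O
Why: Intramolecular Claisen (Dieckmann-type) condensation of the ethyl ketone enolate onto the ester closes ring A (6-exo-trig) and aromatises to diol 13, whose C4–H is autoxidised by air in base to the hydroxyquinone, as known for aryne-derived keto esters of this type; C1 stems from the ketone on C8a, so the methyl sits on C2 and the hydroxyl on C3.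

**Step 7**
Reactants: 14 3-hydroxy-2,6,7-trimethyl-8-(2,4,5-trimethoxyphenyl)naphthalene-1,4-dione
Product: 19 2-hydroxy-6,7-dimethyl-8-(2,4,5-trimethoxyphenyl)naphthalene-1,4-dione, via hydroxytrione 15 (not isolated), via indanone hydroxy acid 16 (not isolated), via ring-opened keto acid 17 (not isolated), via aldol hydroxy acid 18 (not isolated)
Conditions: H2O2 (30% aq.), Na2CO3, dioxane/H2O, 70 °C, N2; Na2SO3 quench; then CuSO4, NaOH, H2O, 70 °C; aq. HCl work-up
Reagents that add atoms: hydrogen peroxide, OO
Why: This is the Hooker oxidation of a 2-hydroxy-3-alkyl-1,4-naphthoquinone with methyl as the alkyl group: alkaline peroxide hydroxylates the methyl-bearing C2 to trione 15, hydroxide adds to C3, and a benzilic acid shift moves C2 from C3 to C4, contracting ring A to the five-membered hydroxy acid 16, whose carboxyl carbon is the former C3. Divalent copper in NaOH then cleaves the C2–C4 diol bond to 17, which carries an aryl glyoxylic acid on C4a and a methyl 1,2-diketone on C8a. The methyl carbon, as its enolate, adds to the C4 ketone (intramolecular aldol, 6-enolendo-exo-trig) and re-forms a six-membered ring A in 18, and a second oxidation by divalent copper expels the former C3 as CO2 to give quinone 19. No stereocentre survives, since the two carbinol centres of 16 and the one of 18 are destroyed in the events that follow. The step needs complete transposition of oxygen from C3 to C2, and connectivity fixes this: C2 never leaves C1 and ends as the oxygen-bearing carbon, while the old methyl carbon becomes C3–H, whichever carbonyl of the diketone takes up hydroxide in the benzilic acid shift. The remaining demand is that 19, with its free C3–H, is not oxidised further; this is addressed by destroying excess peroxide before copper is added, by working under N2, and by using little more than the four equivalents of CuSO4 that the two oxidations consume.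

**Step 8**
Reactants: 19 2-hydroxy-6,7-dimethyl-8-(2,4,5-trimethoxyphenyl)naphthalene-1,4-dione
Product: 20 2-methoxy-6,7-dimethyl-8-(2,4,5-trimethoxyphenyl)naphthalene-1,4-dione
Conditions: MeOH, HCl (cat.), reflux
Reagents that add atoms: methanol, CO
Why: Acid-catalysed addition–elimination at C2 (vinylogous Fischer esterification of a 2-hydroxyquinone) keeps the three oxygenated carbons at C1, C2 and C4 and should give the para-quinone methyl ether as the stable isomer, as in the known conversion of 2-hydroxy-1,4-naphthoquinone into its methyl ether.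

**Compound list**
1 | 3,4-dimethylphenol | Cc1ccc(O)cc1C | starting material
2 | 2-bromo-4,5-dimethylphenol | Cc1cc(O)c(Br)cc1C | intermediate
3 | 6-bromo-2-iodo-3,4-dimethylphenol | Cc1cc(Br)c(O)c(I)c1C | intermediate
4 | 2,4,5-trimethoxyphenylboronic acid | OB(O)c1cc(OC)c(OC)cc1OC | starting material
5 | 6-bromo-3,4-dimethyl-2-(2,4,5-trimethoxyphenyl)phenol | Cc1cc(Br)c(O)c(-c2cc(OC)c(OC)cc2OC)c1C | intermediate
6 | [6-bromo-3,4-dimethyl-2-(2,4,5-trimethoxyphenyl)phenoxy]trimethylsilane (not isolated) | Cc1cc(Br)c(O[Si](C)(C)C)c(-c2cc(OC)c(OC)cc2OC)c1C | intermediate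
7 | lithium 3,4-dimethyl-2-(2,4,5-trimethoxyphenyl)-6-(trimethylsilyl)phenoxide (not isolated) | [Li+].[O-]c1c([Si](C)(C)C)cc(C)c(C)c1-c2cc(OC)c(OC)cc2OC | intermediate
8 | 3,4-dimethyl-2-(2,4,5-trimethoxyphenyl)-6-(trimethylsilyl)phenyl trifluoromethanesulfonate | Cc1cc([Si](C)(C)C)c(OS(=O)(=O)C(F)(F)F)c(-c2cc(OC)c(OC)cc2OC)c1C | intermediate
9 | methyl 3-oxopentanoate | CCC(=O)CC(=O)OC | starting material
10 | 4,5-dimethyl-3-(2,4,5-trimethoxyphenyl)benzyne (1,2-didehydrobenzene; not isolated) | CC1=CC#CC(-c2cc(OC)c(OC)cc2OC)=C1C | intermediate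
11 | cesium 7-ethyl-8-(methoxycarbonyl)-3,4-dimethyl-5-(2,4,5-trimethoxyphenyl)bicyclo[4.2.0]octa-1,3,5-trien-7-olate (carbinol carbon on C8a, ester-bearing CH on C4a; diastereomer mixture, both centres lost on fragmentation; not isolated) | CCC1([O-])C(C(=O)OC)c2cc(C)c(C)c(-c3cc(OC)c(OC)cc3OC)c21.[Cs+] | intermediate
12 | methyl 2-[4,5-dimethyl-2-propanoyl-3-(2,4,5-trimethoxyphenyl)phenyl]acetate | CCC(=O)c1c(-c2cc(OC)c(OC)cc2OC)c(C)c(C)cc1CC(=O)OC | intermediate
13 | 2,6,7-trimethyl-8-(2,4,5-trimethoxyphenyl)naphthalene-1,3-diol (not isolated) | Cc1c(O)cc2cc(C)c(C)c(-c3cc(OC)c(OC)cc3OC)c2c1O | intermediate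
14 | 3-hydroxy-2,6,7-trimethyl-8-(2,4,5-trimethoxyphenyl)naphthalene-1,4-dione | CC1=C(O)C(=O)c2cc(C)c(C)c(-c3cc(OC)c(OC)cc3OC)c2C1=O | intermediate
15 | 2-hydroxy-2,6,7-trimethyl-8-(2,4,5-trimethoxyphenyl)naphthalene-1,3,4(2H)-trione (racemic; not isolated) | CC1(O)C(=O)C(=O)c2cc(C)c(C)c(-c3cc(OC)c(OC)cc3OC)c2C1=O | intermediate
16 | 1,2-dihydroxy-2,5,6-trimethyl-3-oxo-4-(2,4,5-trimethoxyphenyl)indane-1-carboxylic acid (present as its sodium salt; configuration at the two carbinol centres unspecified; not isolated) | CC1(O)C(=O)c2c(-c3cc(OC)c(OC)cc3OC)c(C)c(C)cc2C1(O)C(O)=O | intermediate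
17 | 2-[4,5-dimethyl-2-(2-oxopropanoyl)-3-(2,4,5-trimethoxyphenyl)phenyl]-2-oxoacetic acid (sodium salt; not isolated) | CC(=O)C(=O)c1c(-c2cc(OC)c(OC)cc2OC)c(C)c(C)cc1C(=O)C(O)=O | intermediate
18 | 1-hydroxy-6,7-dimethyl-3,4-dioxo-5-(2,4,5-trimethoxyphenyl)-1,2,3,4-tetrahydronaphthalene-1-carboxylic acid (sodium salt, racemic; not isolated) | O=C1C(=O)c2c(-c3cc(OC)c(OC)cc3OC)c(C)c(C)cc2C(O)(C(O)=O)C1 | intermediate
19 | 2-hydroxy-6,7-dimethyl-8-(2,4,5-trimethoxyphenyl)naphthalene-1,4-dione | OC1=CC(=O)c2cc(C)c(C)c(-c3cc(OC)c(OC)cc3OC)c2C1=O | intermediate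
20 | 2-methoxy-6,7-dimethyl-8-(2,4,5-trimethoxyphenyl)naphthalene-1,4-dione | COC1=CC(=O)c2cc(C)c(C)c(-c3cc(OC)c(OC)cc3OC)c2C1=O | target

**Step count and risk**
Total step count: 8. Longest linear sequence: 8 steps (1 to 20).

Steps most likely to fail:

1. **Step 7 (Hooker oxidation).** Hydroxylation at C2 may be slowed by the neighbouring C1 carbonyl and ring C, and the product, whose ring A carries a free C3–H, may be degraded by further oxidation during the copper stage. The fallback gives up carbon deletion and places the methoxy oxygen on C2 during the annulation, then removes the C3 oxygen by reduction. It sets out from 8. The aryne 10 generated from 8 (CsF, MeCN, 80 °C) is trapped with purchased methyl 4-methoxy-3-oxobutanoate F1 to give methyl 2-[2-(2-methoxyacetyl)-4,5-dimethyl-3-(2,4,5-trimethoxyphenyl)phenyl]acetate F2. NaOMe in MeOH, then air, should close ring A through 2-methoxy-6,7-dimethyl-8-(2,4,5-trimethoxyphenyl)naphthalene-1,3-diol F3 to 3-hydroxy-2-methoxy-6,7-dimethyl-8-(2,4,5-trimethoxyphenyl)naphthalene-1,4-dione F4. Tf2O and pyridine convert this into 3-methoxy-6,7-dimethyl-1,4-dioxo-5-(2,4,5-trimethoxyphenyl)-1,4-dihydronaphthalen-2-yl trifluoromethanesulfonate F5. Reduction of the C–O bond with Pd(OAc)2, dppp and Et3SiH in DMF at 60 °C (air on work-up to return any hydroquinone) comes back to the route at the target 20.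

2. **Step 5 (aryne acyl-alkylation).** The enolate may add to C8a instead of C4a, the aryne may be captured by the ortho-methoxy oxygen of ring C (cyclisation with loss of methyl), or the aryl anion may be protonated before it reaches the ketone. The fallback leaves ring C out of the aryne and lets a chlorine on C8 steer the addition by induction; ring C is attached afterwards. It sets out from 2. Chlorination (N-chlorosuccinimide, TsOH cat., MeCN) gives 6-bromo-2-chloro-3,4-dimethylphenol F6. The sequence of step 4 (HMDS; n-BuLi, which exchanges only bromine; Tf2O) passes through (6-bromo-2-chloro-3,4-dimethylphenoxy)trimethylsilane F7 and lithium 2-chloro-3,4-dimethyl-6-(trimethylsilyl)phenoxide F8 to 2-chloro-3,4-dimethyl-6-(trimethylsilyl)phenyl trifluoromethanesulfonate F9. CsF and 9 in MeCN at 80 °C generate 3-chloro-4,5-dimethylbenzyne F10, which should give methyl 2-(3-chloro-4,5-dimethyl-2-propanoylphenyl)acetate F11 with the nucleophile meta to chlorine. Suzuki coupling of F11 with 4 (Pd(OAc)2, SPhos, K3PO4, toluene, 100 °C) comes back to the route at 12; any ring closure under the basic conditions would only anticipate step 6.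

3. **Step 3 (chemoselective Suzuki coupling).** Oxidative addition at the unhindered C–Br bond may compete with the hindered C–I bond, or slow coupling may allow protodeboronation of the electron-rich boronic acid. The fallback removes the second halogen and installs silicon and iodine by carbamate-directed ortho-metalation. It sets out from 1. NaH and diethylcarbamoyl chloride give 3,4-dimethylphenyl diethylcarbamate F12. s-BuLi/TMEDA in THF at −78 °C and Me3SiCl give 4,5-dimethyl-2-(trimethylsilyl)phenyl diethylcarbamate F13 by lithiation at the less hindered ortho site. A second lithiation at the remaining ortho site and I2 give 2-iodo-3,4-dimethyl-6-(trimethylsilyl)phenyl diethylcarbamate F14. Suzuki coupling with 4 (Pd(OAc)2, SPhos, K3PO4, toluene/H2O, 100 °C), now with no competing halide, gives 3,4-dimethyl-2-(2,4,5-trimethoxyphenyl)-6-(trimethylsilyl)phenyl diethylcarbamate F15. LiAlH4 in THF at reflux releases 3,4-dimethyl-2-(2,4,5-trimethoxyphenyl)-6-(trimethylsilyl)phenol F16, and Tf2O with pyridine in CH2Cl2 comes back to the route at 8.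

**Further compounds**
F1 | step 7 | methyl 4-methoxy-3-oxobutanoate (purchased) | COCC(=O)CC(=O)OC
F2 | step 7 | methyl 2-[2-(2-methoxyacetyl)-4,5-dimethyl-3-(2,4,5-trimethoxyphenyl)phenyl]acetate | COCC(=O)c1c(-c2cc(OC)c(OC)cc2OC)c(C)c(C)cc1CC(=O)OC
F3 | step 7 | 2-methoxy-6,7-dimethyl-8-(2,4,5-trimethoxyphenyl)naphthalene-1,3-diol | COc1c(O)cc2cc(C)c(C)c(-c3cc(OC)c(OC)cc3OC)c2c1O
F4 | step 7 | 3-hydroxy-2-methoxy-6,7-dimethyl-8-(2,4,5-trimethoxyphenyl)naphthalene-1,4-dione | COC1=C(O)C(=O)c2cc(C)c(C)c(-c3cc(OC)c(OC)cc3OC)c2C1=O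
F5 | step 7 | 3-methoxy-6,7-dimethyl-1,4-dioxo-5-(2,4,5-trimethoxyphenyl)-1,4-dihydronaphthalen-2-yl trifluoromethanesulfonate | COC1=C(OS(=O)(=O)C(F)(F)F)C(=O)c2cc(C)c(C)c(-c3cc(OC)c(OC)cc3OC)c2C1=O
F6 | step 5 | 6-bromo-2-chloro-3,4-dimethylphenol | Cc1cc(Br)c(O)c(Cl)c1C
F7 | step 5 | (6-bromo-2-chloro-3,4-dimethylphenoxy)trimethylsilane | Cc1cc(Br)c(O[Si](C)(C)C)c(Cl)c1C
F8 | step 5 | lithium 2-chloro-3,4-dimethyl-6-(trimethylsilyl)phenoxide | [Li+].[O-]c1c(Cl)c(C)c(C)cc1[Si](C)(C)C
F9 | step 5 | 2-chloro-3,4-dimethyl-6-(trimethylsilyl)phenyl trifluoromethanesulfonate | Cc1cc([Si](C)(C)C)c(OS(=O)(=O)C(F)(F)F)c(Cl)c1C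
F10 | step 5 | 3-chloro-4,5-dimethylbenzyne | CC1=CC#CC(Cl)=C1C
F11 | step 5 | methyl 2-(3-chloro-4,5-dimethyl-2-propanoylphenyl)acetate | CCC(=O)c1c(Cl)c(C)c(C)cc1CC(=O)OC
F12 | step 3 | 3,4-dimethylphenyl diethylcarbamate | CCN(CC)C(=O)Oc1ccc(C)c(C)c1
F13 | step 3 | 4,5-dimethyl-2-(trimethylsilyl)phenyl diethylcarbamate | CCN(CC)C(=O)Oc1cc(C)c(C)cc1[Si](C)(C)C
F14 | step 3 | 2-iodo-3,4-dimethyl-6-(trimethylsilyl)phenyl diethylcarbamate | CCN(CC)C(=O)Oc1c(I)c(C)c(C)cc1[Si](C)(C)C
F15 | step 3 | 3,4-dimethyl-2-(2,4,5-trimethoxyphenyl)-6-(trimethylsilyl)phenyl diethylcarbamate | CCN(CC)C(=O)Oc1c(-c2cc(OC)c(OC)cc2OC)c(C)c(C)cc1[Si](C)(C)C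
F16 | step 3 | 3,4-dimethyl-2-(2,4,5-trimethoxyphenyl)-6-(trimethylsilyl)phenol | Cc1cc([Si](C)(C)C)c(O)c(-c2cc(OC)c(OC)cc2OC)c1C
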